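## Retrosynthetic overview

1. Target 16 ⇐ tri-O-allyl ether 15 by one global O-deallylation at the end.
2. 15 ⇐ phenol 6 + enal 12: the pyran ring is cut at C4–C4a and O1–C2. Forward, a chiral-Brønsted-acid-catalysed formal [3+3] annulation (ortho-hydroxyalkylation, dehydration to an ortho-quinone methide, oxa-6π closure) forms both bonds and the only stereocentre, C2. Rings A and B are bought; the pyran ring is the only ring formed.
3. Enabling feature: ring B is a catechol mono-ether. Its free phenolic oxygen on C3 (future O1) has exactly one open ortho position, the C2–H (future C4a), because the other ortho carbon C4 carries the second catechol oxygen (future C8–OH, masked as allyl ether). This H–C=C–O–H unit is a C,O-1,3-dinucleophile that matches the C1/C3 dielectrophile of a β,β-disubstituted enal.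
4. 6 ⇐ Claisen–Schmidt condensation of ketone 2 with aldehyde 4 (each from a bought phenol by O-allylation), then 1,4-reduction.
5. 12 ⇐ geranyl acetate 7 by 6,7-epoxidation, selenolate opening/selenoxide elimination and MnO2 oxidation.

Key step: step 9

Remark: C2 of the target is (R) (O1 > C3 > CH2 > CH3). The sense of induction of the chiral acid on this substrate class cannot be assigned beforehand, so the catalyst in step 9 is used as whichever antipode a first assay against racemic material shows to give (R)-15.

## Route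

Step 1
Reactants: 1 2,4-dihydroxyacetophenone
Product: 2 1-[2,4-bis(prop-2-en-1-yloxy)phenyl]ethan-1-one
Conditions: allyl bromide (2.5 equiv), K2CO3, DMF, 60 °C
Reagents that add atoms: allyl bromide, C=CCBr
Why: Williamson etherification; excess base and gentle heating should also alkylate the hydrogen-bonded 2-OH.

Step 2
Reactants: 3 3,4-dihydroxybenzaldehyde
Product: 4 3-hydroxy-4-(prop-2-en-1-yloxy)benzaldehyde
Conditions: allyl bromide (1.05 equiv), NaHCO3, NaI (cat.), DMF, 40 °C
Reagents that add atoms: allyl bromide, C=CCBr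
Why: Regioselective Williamson mono-alkylation; the 4-OH para to the formyl group is the more acidic, so the weak base should ionise and alkylate it preferentially.

Step 3
Reactants: 2 1-[2,4-bis(prop-2-en-1-yloxy)phenyl]ethan-1-one; 4 3-hydroxy-4-(prop-2-en-1-yloxy)benzaldehyde
Product: 5 (2E)-1-[2,4-bis(prop-2-en-1-yloxy)phenyl]-3-[3-hydroxy-4-(prop-2-en-1-yloxy)phenyl]prop-2-en-1-one
Conditions: KOH (aq. 50 %), EtOH, rt; then dilute HCl
Reagents that add atoms: none
Why: Claisen–Schmidt condensation; the meta-phenoxide is not conjugated with the aldehyde, which stays electrophilic, and the (E)-enone is the thermodynamic product.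

Step 4
Reactants: 5 (2E)-1-[2,4-bis(prop-2-en-1-yloxy)phenyl]-3-[3-hydroxy-4-(prop-2-en-1-yloxy)phenyl]prop-2-en-1-one
Product: 6 1-[2,4-bis(prop-2-en-1-yloxy)phenyl]-3-[3-hydroxy-4-(prop-2-en-1-yloxy)phenyl]propan-1-one
Conditions: Cu(OAc)2·H2O (5 mol %), 1,2-bis(diphenylphosphino)benzene (5 mol %), Ph2SiH2 (2.5 equiv), t-BuOH, toluene, 0 °C to rt; then aq. NaOH, acidify
Reagents that add atoms: none
Why: Copper hydride conjugate reduction; the monovalent copper hydride formed in situ should deliver hydride 1,4 to the enone only, leaving the isolated O-allyl alkenes and the hindered aryl ketone untouched.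

Step 5
Reactants: 7 geranyl acetate
Product: 8 racemic (2E)-5-(3,3-dimethyloxiran-2-yl)-3-methylpent-2-en-1-yl acetate
Conditions: mCPBA (1.05 equiv), NaHCO3, CH2Cl2, 0 °C
Reagents that add atoms: mCPBA, OOC(=O)c1cccc(Cl)c1
Why: Prilezhaev epoxidation; the electron-rich 6,7-alkene should react far faster than the 2,3-alkene deactivated by the allylic acetate, and the racemic epoxide centre is removed again in step 7.

Step 6
Reactants: 8 racemic (2E)-5-(3,3-dimethyloxiran-2-yl)-3-methylpent-2-en-1-yl acetate
Product: 9 racemic (2E)-5-(3,3-dimethyloxiran-2-yl)-3-methylpent-2-en-1-ol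
Conditions: K2CO3 (cat.), MeOH, rt
Reagents that add atoms: none
Why: Base-catalysed transesterification (methanolysis of the acetate); the trisubstituted epoxide is stable to carbonate in methanol at room temperature.

Step 7
Reactants: 9 racemic (2E)-5-(3,3-dimethyloxiran-2-yl)-3-methylpent-2-en-1-ol
Product: 11 (2E,5E)-3,7-dimethylocta-2,5-diene-1,7-diol, via hydroxy selenide 10 (not isolated)
Conditions: (PhSe)2, NaBH4, EtOH, rt to reflux; then THF, 30 % H2O2, 0 °C to rt
Reagents that add atoms: none
Why: Epoxide-to-allylic-alcohol transposition; the selenolate should open the epoxide at the less hindered C6, and selenoxide syn-elimination can only go towards C5 (C7 has no hydrogen), giving the (E)-configured tertiary allylic alcohol.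

Step 8
Reactants: 11 (2E,5E)-3,7-dimethylocta-2,5-diene-1,7-diol
Product: 12 (2E,5E)-7-hydroxy-3,7-dimethylocta-2,5-dienal
Conditions: activated MnO2 (excess), CH2Cl2, rt
Reagents that add atoms: none
Why: Allylic alcohol oxidation with MnO2; only the primary allylic alcohol can be oxidised, the tertiary alcohol is inert, and the 2E geometry should be retained.

Step 9
Reactants: 6 1-[2,4-bis(prop-2-en-1-yloxy)phenyl]-3-[3-hydroxy-4-(prop-2-en-1-yloxy)phenyl]propan-1-one; 12 (2E,5E)-7-hydroxy-3,7-dimethylocta-2,5-dienal
Product: 15 1-[2,4-bis(prop-2-en-1-yloxy)phenyl]-3-[(2R)-2-[(2E)-4-hydroxy-4-methylpent-2-en-1-yl]-2-methyl-8-(prop-2-en-1-yloxy)-2H-chromen-5-yl]propan-1-one, via ortho-hydroxyalkyl carbinol 13 (not isolated), via ortho-quinone methide 14 (not isolated)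
Conditions: 3,3'-bis(2,4,6-triisopropylphenyl)-1,1'-binaphthyl-2,2'-diyl N-triflylphosphoramide (10 mol %, antipode that gives (R)-15), 12 (1.3 equiv, added slowly), 5 Å molecular sieves, toluene, −40 to −10 °C; Et3N quench
Reagents that add atoms: none
Why: Proposed new method: the bifunctional chiral N-triflylphosphoramide should hydrogen-bond the only free phenolic O–H of 6 (ring B, C3–OH) and protonate enal 12, so that Friedel–Crafts hydroxyalkylation occurs at the single open ortho carbon C2 to give carbinol 13, whose acid-promoted dehydration generates the vinylogous ortho-quinone methide 14 (equivalently a hydroxyaryl-stabilised allyl cation) as a contact ion pair with the chiral phosphoramide anion. Closure of the pyran ring is a 6-endo O–C bond formation, formally a disrotatory oxa-6π electrocyclisation of the (Z)-configured 1-oxatriene, so the O1–C2 bond follows the C4–C4a bond in the same flask. The closest known reaction types are the racemic thermal or acid/amine-mediated phenol–enal formal [3+3] chromene annulation and the chiral N-triflylphosphoramide-catalysed intramolecular allylic substitution of ortho-hydroxyaryl allylic alcohols to 2,2-disubstituted 2H-chromenes; new here are their merger in one pot and the differentiation of a methyl group from a CH2R arm. The C2 stereocentre is catalyst-controlled: the anion held at the phenolic O–H should shield one face of the (E)-configured C(CH3)(CH2R) terminus during O–C bond formation. The step needs ortho- over para-attack and ring B over ring A selectivity, which the hydrogen-bond-directed delivery to the only ring carrying a free OH, the O-allyl group blocking the second ortho position (C4) and the acyl-deactivated, OH-free ring A should secure. It also needs the isolated tertiary allylic alcohol and the skipped diene to survive, which low temperature, low acid loading and the (E)-alkene (the side-chain OH cannot reach C2) are expected to ensure.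

Step 10
Reactants: 15 1-[2,4-bis(prop-2-en-1-yloxy)phenyl]-3-[(2R)-2-[(2E)-4-hydroxy-4-methylpent-2-en-1-yl]-2-methyl-8-(prop-2-en-1-yloxy)-2H-chromen-5-yl]propan-1-one
Product: 16 1-(2,4-dihydroxyphenyl)-3-[(2R)-8-hydroxy-2-[(2E)-4-hydroxy-4-methylpent-2-en-1-yl]-2-methyl-2H-chromen-5-yl]propan-1-one
Conditions: Pd(PPh3)4 (10 mol %), K2CO3, degassed MeOH, rt; pH 6 buffer work-up
Reagents that add atoms: none
Why: Tsuji–Trost-type deallylation; zerovalent palladium should ionise the three unsubstituted aryl allyl ethers to π-allyl complexes that methanol/methoxide intercepts, while the hindered tertiary ring allylic ether and the unactivated tertiary allylic alcohol ionise far more slowly, so C2 is not touched.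

## Compound list

1 | 2,4-dihydroxyacetophenone | CC(=O)c1ccc(O)cc1O | starting material
2 | 1-[2,4-bis(prop-2-en-1-yloxy)phenyl]ethan-1-one | CC(=O)c1ccc(OCC=C)cc1OCC=C | intermediate
3 | 3,4-dihydroxybenzaldehyde | O=Cc1ccc(O)c(O)c1 | starting material
4 | 3-hydroxy-4-(prop-2-en-1-yloxy)benzaldehyde | O=Cc1ccc(OCC=C)c(O)c1 | intermediate
5 | (2E)-1-[2,4-bis(prop-2-en-1-yloxy)phenyl]-3-[3-hydroxy-4-(prop-2-en-1-yloxy)phenyl]prop-2-en-1-one | C=CCOc1ccc(C(=O)/C=C/c2ccc(OCC=C)c(O)c2)c(OCC=C)c1 | intermediate
6 | 1-[2,4-bis(prop-2-en-1-yloxy)phenyl]-3-[3-hydroxy-4-(prop-2-en-1-yloxy)phenyl]propan-1-one | C=CCOc1ccc(C(=O)CCc2ccc(OCC=C)c(O)c2)c(OCC=C)c1 | intermediate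
7 | geranyl acetate, (2E)-3,7-dimethylocta-2,6-dien-1-yl acetate | CC(=O)OC/C=C(\C)CCC=C(C)C | starting material
8 | racemic (2E)-5-(3,3-dimethyloxiran-2-yl)-3-methylpent-2-en-1-yl acetate | CC(=O)OC/C=C(\C)CCC1OC1(C)C | intermediate
9 | racemic (2E)-5-(3,3-dimethyloxiran-2-yl)-3-methylpent-2-en-1-ol | OC/C=C(\C)CCC1OC1(C)C | intermediate
10 | racemic (2E)-3,7-dimethyl-6-(phenylselanyl)oct-2-ene-1,7-diol (not isolated) | OC/C=C(\C)CCC([Se]c1ccccc1)C(C)(C)O | intermediate
11 | (2E,5E)-3,7-dimethylocta-2,5-diene-1,7-diol | OC/C=C(\C)C/C=C/C(C)(C)O | intermediate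
12 | (2E,5E)-7-hydroxy-3,7-dimethylocta-2,5-dienal | O=C/C=C(\C)C/C=C/C(C)(C)O | intermediate
13 | 1-[2,4-bis(prop-2-en-1-yloxy)phenyl]-3-{2-[(2E,5E)-1,7-dihydroxy-3,7-dimethylocta-2,5-dien-1-yl]-3-hydroxy-4-(prop-2-en-1-yloxy)phenyl}propan-1-one, either configuration at the carbinol carbon (not isolated) | OC(/C=C(\C)C/C=C/C(C)(C)O)c1c(CCC(=O)c2ccc(OCC=C)cc2OCC=C)ccc(OCC=C)c1O | intermediate
14 | (6Z)-6-[(2E,5E)-7-hydroxy-3,7-dimethylocta-2,5-dien-1-ylidene]-2-(prop-2-en-1-yloxy)-5-{3-[2,4-bis(prop-2-en-1-yloxy)phenyl]-3-oxopropyl}cyclohexa-2,4-dien-1-one (not isolated) | O=C1C(OCC=C)=CC=C(CCC(=O)c2ccc(OCC=C)cc2OCC=C)/C1=C/C=C(\C)C/C=C/C(C)(C)O | intermediate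
15 | 1-[2,4-bis(prop-2-en-1-yloxy)phenyl]-3-[(2R)-2-[(2E)-4-hydroxy-4-methylpent-2-en-1-yl]-2-methyl-8-(prop-2-en-1-yloxy)-2H-chromen-5-yl]propan-1-one | CC(C)(O)/C=C/C[C@]1(C)C=Cc2c(CCC(=O)c3ccc(OCC=C)cc3OCC=C)ccc(OCC=C)c2O1 | intermediate
16 | 1-(2,4-dihydroxyphenyl)-3-[(2R)-8-hydroxy-2-[(2E)-4-hydroxy-4-methylpent-2-en-1-yl]-2-methyl-2H-chromen-5-yl]propan-1-one | CC(C)(O)/C=C/C[C@]1(C)C=Cc2c(CCC(=O)c3ccc(O)cc3O)ccc(O)c2O1 | target

## Step count and risks

Total step count: 10. Longest linear sequence: 6 steps (7 → 8 → 9 → 11 → 12 → 15 → 16).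

Steps most likely to fail:

1. Step 9 (bears the new-method label). The catalyst may not distinguish the methyl group from the CH2R arm well enough, so the enantiomeric purity could be low. C–C bond formation at the hindered ortho carbon may be slow and lose out to para attack. The acid may also ionise the tertiary allylic alcohol or move the skipped diene into conjugation. Fallback with known chemistry: it sets out from phenol 6 and enal 12. Heating the two with Ti(OEt)4 in toluene at reflux (metal-phenoxide-templated, ortho-specific chromene annulation) should give racemic tri-O-allyl chromene F1. Preparative chromatography on a chiral stationary phase then separates the enantiomers; the (R)-enantiomer is 15, where the fallback rejoins the route, and the (S)-configured tri-O-allyl chromene F2 is set aside.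

2. Step 10. The palladium catalyst may also ionise the chromene's own tertiary allylic aryl ether, which would open the ring and erode enantiopurity. Removal of the electron-rich 8-O-allyl group may be incomplete, and the freed polyphenol may oxidise in air under base. Fallback: it sets out from 15. Isomerisation of the three allyl ethers with [Ir(cod)(PMePh2)2]PF6 (activated with H2, then THF, rt) should give the tris[(E)-prop-1-enyl] ether F3. Neutral hydrolysis of the enol ethers with HgCl2 and HgO in aqueous acetone at rt returns to the route at 16.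

3. Step 4. The free phenol may consume hydride and stall the reduction. Forcing it could over-reduce the aryl ketone or hydrometalate or isomerise the O-allyl groups. Fallback: it sets out from ketone 2 and avoids the enone. Claisen condensation of 2 with diethyl carbonate (NaH, THF, reflux) gives ethyl 3-[2,4-bis(prop-2-en-1-yloxy)phenyl]-3-oxopropanoate F4. One-pot reductive Knoevenagel alkylation of F4 with aldehyde 4 and the Hantzsch ester diethyl 2,6-dimethyl-1,4-dihydropyridine-3,5-dicarboxylate (L-proline cat., EtOH, rt) gives racemic ethyl 3-[2,4-bis(prop-2-en-1-yloxy)phenyl]-2-{[3-hydroxy-4-(prop-2-en-1-yloxy)phenyl]methyl}-3-oxopropanoate F5. Saponification and decarboxylation (NaOH, aq. EtOH, reflux; then acid) returns to the route at 6.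

Further compounds

F1 | step 9 | racemic 1-[2,4-bis(prop-2-en-1-yloxy)phenyl]-3-[2-[(2E)-4-hydroxy-4-methylpent-2-en-1-yl]-2-methyl-8-(prop-2-en-1-yloxy)-2H-chromen-5-yl]propan-1-one | CC(C)(O)/C=C/CC1(C)C=Cc2c(CCC(=O)c3ccc(OCC=C)cc3OCC=C)ccc(OCC=C)c2O1
F2 | step 9 | 1-[2,4-bis(prop-2-en-1-yloxy)phenyl]-3-[(2S)-2-[(2E)-4-hydroxy-4-methylpent-2-en-1-yl]-2-methyl-8-(prop-2-en-1-yloxy)-2H-chromen-5-yl]propan-1-one | CC(C)(O)/C=C/C[C@@]1(C)C=Cc2c(CCC(=O)c3ccc(OCC=C)cc3OCC=C)ccc(OCC=C)c2O1
F3 | step 10 | 1-{2,4-bis[(1E)-prop-1-en-1-yloxy]phenyl}-3-[(2R)-2-[(2E)-4-hydroxy-4-methylpent-2-en-1-yl]-2-methyl-8-[(1E)-prop-1-en-1-yloxy]-2H-chromen-5-yl]propan-1-one | CC(C)(O)/C=C/C[C@]1(C)C=Cc2c(CCC(=O)c3ccc(O/C=C/C)cc3O/C=C/C)ccc(O/C=C/C)c2O1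
F4 | step 4 | ethyl 3-[2,4-bis(prop-2-en-1-yloxy)phenyl]-3-oxopropanoate | CCOC(=O)CC(=O)c1ccc(OCC=C)cc1OCC=C
F5 | step 4 | racemic ethyl 3-[2,4-bis(prop-2-en-1-yloxy)phenyl]-2-{[3-hydroxy-4-(prop-2-en-1-yloxy)phenyl]methyl}-3-oxopropanoate | CCOC(=O)C(Cc1ccc(OCC=C)c(O)c1)C(=O)c1ccc(OCC=C)cc1OCC=C
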